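## Plan

- The target is the 3-O-caffeoyl-4-O-p-coumaroyl ester of natural quinic acid, (1R,3R,4S,5R). Its enabling feature is C1, a quaternary carbinol carbon that bears the carboxyl C7 and sits between two ring CH2 groups (C2, C6) in a six-membered carbocycle. C1 is therefore the α-carbon of an α-oxygenated acrolein, and the ring C1–C6 is its butadiene adduct.
- Retrosynthetic cuts, in order: the O4–p-coumaroyl and O3–caffeoyl ester bonds; the C7–O5 lactone bond; the C3–O and C4–O bonds (cis-diol back to a C3=C4 alkene); the C5–O/C4–I pair (back to a C4=C5 alkene); last C1–C6 and C2–C3 (retro-[4+2]).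
- Forward: the cyclohexene ring arises first (Diels–Alder). The γ-lactone is the second ring (iodolactonisation) and masks C7 and O5 until the last step. The two arylpropenoyl chains are joined last, caffeoyl at the equatorial O3 before p-coumaroyl at the axial O4.
- Stereochemistry: C1 from the chiral primary ammonium catalyst; C5 from C1 through the lactone tether; C3 and C4 from osmylation anti to the lactone bridge; both E-alkenes come with the commercial cinnamic acids.

Key step: step 3

Remark: ring atoms carry quinate numbering throughout (bicyclic locants 1–5 and 7 coincide with it; bicyclic C8 is quinate C6). Catalyst-bound turnover species (the iminium ions of step 3, the osmate ester of step 8) are described in the Why lines and are not numbered as compounds.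

## Route

Step 1
Reactants: 1 2,2-dimethyl-1,3-dioxan-5-one
Product: 3 2,2-dimethyl-4H-1,3-dioxin-5-yl benzoate, via potassium 2,2-dimethyl-4H-1,3-dioxin-5-olate 2 (not isolated)
Conditions: KHMDS, THF, −78 °C; then BzCl, −78 → 0 °C
Reagents that add atoms: benzoyl chloride, O=C(Cl)c1ccccc1; potassium bis(trimethylsilyl)amide, C[Si](C)(C)[N-][Si](C)(C)C.[K+] (potassium only in intermediate 2)
Why: Deprotonation of the α-alkoxy ketone gives potassium enolate 2, whose hard oxygen is acylated by the acid chloride (O-acylation of an enolate to an enol ester); no stereocentre is involved.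

Step 2
Reactants: 3 2,2-dimethyl-4H-1,3-dioxin-5-yl benzoate
Product: 4 3-oxoprop-1-en-2-yl benzoate (1-formylvinyl benzoate, 2-benzoyloxyacrolein)
Conditions: toluene, 110 °C, BHT (cat.), acetone distilled off; used promptly
Reagents that add atoms: none
Why: Thermal retro-hetero-Diels–Alder cycloreversion of the 4H-1,3-dioxin expels acetone and unveils the enal, the established access to 2-acyloxyacroleins.

Step 3
Reactants: 4 3-oxoprop-1-en-2-yl benzoate; 5 buta-1,3-diene
Product: 6 (S)-1-formylcyclohex-3-en-1-yl benzoate
Conditions: 5 (excess), chiral primary ammonium salt [(2S)-N1-[(2S)-4-methyl-1-(pyrrolidin-1-yl)pentan-2-yl]-3-phenylpropane-1,2-diamine · 2.75 C6F5SO3H, 10 mol %, or its antipode, whichever delivers (S)-6], EtNO2, sealed vessel, 0 °C → rt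
Reagents that add atoms: none
Why: The primary amine of the catalyst condenses with the formyl group of 4 to an iminium ion of lowered LUMO, s-cis butadiene adds across its C=C in a concerted suprafacial [4+2] cycloaddition that forms C1–C6 and C2–C3 at once, and hydrolysis of the product iminium returns the catalyst and aldehyde 6. The closest known reaction type is the enantioselective Diels–Alder reaction of α-acyloxyacroleins with simple dienes under chiral primary ammonium salt (iminium) catalysis. The cyclohexene ring is closed by intermolecular cycloaddition of a four-carbon and a two-carbon unit, both σ-bonds forming in one step, not by cyclisation of a chain. The only new stereocentre, C1, is controlled by the catalyst: hydrogen bonding of a second ammonium group to the benzoate carbonyl fixes the iminium geometry and the benzyl arm screens one enantioface of the dienophile, the catalyst antipode being chosen so that the diene adds to the face that gives (S). The step needs enantioface selectivity only, because C2v-symmetric butadiene rules out regio- and endo/exo isomers, and the 1,1-disubstituted dienophile, activated both as iminium and by the acyloxy group, makes up for the low reactivity of the unsubstituted diene.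

Step 4
Reactants: 6 (S)-1-formylcyclohex-3-en-1-yl benzoate
Product: 7 (S)-1-(benzoyloxy)cyclohex-3-ene-1-carboxylic acid
Conditions: NaClO2, NaH2PO4, 2-methyl-2-butene, t-BuOH/H2O, 0 °C → rt
Reagents that add atoms: sodium chlorite, [Na+].[O-]Cl=O
Why: Pinnick oxidation converts the aldehyde to the acid while the scavenger removes HOCl, so the ring alkene and the benzoate survive and the quaternary C1 cannot epimerise.

Step 5
Reactants: 7 (S)-1-(benzoyloxy)cyclohex-3-ene-1-carboxylic acid
Product: 9 (1S,4R,5R)-1-hydroxy-4-iodo-6-oxabicyclo[3.2.1]octan-7-one, via sodium (S)-1-hydroxycyclohex-3-ene-1-carboxylate 8 (not isolated)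
Conditions: NaOH (2.2 equiv), THF/H2O, 40 °C; then 0 °C, NaHCO3 to pH ≈ 8, I2, KI, 0 °C → rt, dark; extract the neutral lactone
Reagents that add atoms: iodine, II; sodium hydroxide, [Na+].[OH-] (sodium only in intermediate 8)
Why: Saponification at the benzoyl carbonyl frees O1 without touching the C1–O bond, and iodolactonisation of carboxylate 8 then closes the γ-lactone onto C5, the only alkene carbon C7 can reach and only on its own face (C5 set by the tether from C1, iodine trans-diaxial at C4 by anti addition).

Step 6
Reactants: 9 (1S,4R,5R)-1-hydroxy-4-iodo-6-oxabicyclo[3.2.1]octan-7-one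
Product: 10 (1S,5R)-1-hydroxy-6-oxabicyclo[3.2.1]oct-3-en-7-one
Conditions: DBU, THF, reflux
Reagents that add atoms: none
Why: E2 elimination of the axial C4 iodide with the anti-periplanar axial C3–H gives the C3=C4 alkene, elimination toward the bridgehead C5 being excluded by geometry and Bredt's rule.

Step 7
Reactants: 10 (1S,5R)-1-hydroxy-6-oxabicyclo[3.2.1]oct-3-en-7-one
Product: 11 (1S,5R)-1-[(triethylsilyl)oxy]-6-oxabicyclo[3.2.1]oct-3-en-7-one
Conditions: TESOTf, 2,6-lutidine, CH2Cl2, 0 °C
Reagents that add atoms: triethylsilyl trifluoromethanesulfonate, CC[Si](CC)(CC)OS(=O)(=O)C(F)(F)F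
Why: Silyl triflate with a hindered base silylates the tertiary alcohol (silyl ether formation), removing O1 from the later acylations with a group that the final acid step cleaves.

Step 8
Reactants: 11 (1S,5R)-1-[(triethylsilyl)oxy]-6-oxabicyclo[3.2.1]oct-3-en-7-one
Product: 12 (1S,3R,4R,5R)-3,4-dihydroxy-1-[(triethylsilyl)oxy]-6-oxabicyclo[3.2.1]octan-7-one (1-O-triethylsilyl derivative of the 1,5-lactone of natural quinic acid)
Conditions: OsO4 (cat.), NMO, acetone/H2O, rt
Reagents that add atoms: osmium tetroxide (catalytic oxygen carrier), O=[Os](=O)(=O)=O; N-methylmorpholine N-oxide, C[N+]1([O-])CCOCC1; water, O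
Why: Catalytic syn-dihydroxylation through a cyclic osmate ester takes place on the open face of the C3=C4 alkene, anti to the lactone bridge and to the allylic C5 oxygen, which sets C3 and C4 cis to each other and trans to O5 as in quinic acid.

Step 9
Reactants: 13 caffeic acid
Product: 14 3,4-di-O-acetylcaffeic acid [(E)-3-(3,4-diacetoxyphenyl)prop-2-enoic acid]
Conditions: Ac2O, pyridine, rt; aq. HCl work-up
Reagents that add atoms: acetic anhydride, CC(=O)OC(C)=O
Why: Acetylation of both phenols (nucleophilic acyl substitution) masks the catechol for acid chloride formation and leaves the E-alkene and the free acid unchanged after aqueous work-up.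

Step 10
Reactants: 14 3,4-di-O-acetylcaffeic acid
Product: 15 3,4-di-O-acetylcaffeoyl chloride
Conditions: (COCl)2, DMF (cat.), CH2Cl2, 0 °C → rt; concentrate, use crude
Reagents that add atoms: oxalyl chloride, O=C(Cl)C(Cl)=O
Why: Vilsmeier-type activation converts the acid to the acid chloride under conditions that aryl acetates and the cinnamoyl alkene tolerate.

Step 11
Reactants: 12 1-O-triethylsilyl quinide diol; 15 3,4-di-O-acetylcaffeoyl chloride
Product: 16 3-O-(3,4-di-O-acetylcaffeoyl)-1-O-triethylsilyl-1,5-quinide (ester on the equatorial C3 oxygen, axial 4-OH free)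
Conditions: 15 (1.05 equiv), pyridine, CH2Cl2, −20 → 0 °C
Reagents that add atoms: none
Why: Acylation with an acid chloride goes to the equatorial 3-OH in preference to the axial 4-OH, which is flanked by the lactone bridgehead, while O1 is silylated and O5 is held in the lactone (regioselective esterification of a cis-diol).

Step 12
Reactants: 17 p-coumaric acid
Product: 18 4-O-acetyl-p-coumaric acid [(E)-3-(4-acetoxyphenyl)prop-2-enoic acid]
Conditions: Ac2O, pyridine, rt; aq. HCl work-up
Reagents that add atoms: acetic anhydride, CC(=O)OC(C)=O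
Why: Phenol acetylation as in step 9 masks the phenol for acid chloride formation.

Step 13
Reactants: 18 4-O-acetyl-p-coumaric acid
Product: 19 4-O-acetyl-p-coumaroyl chloride
Conditions: (COCl)2, DMF (cat.), CH2Cl2, 0 °C → rt; concentrate, use crude
Reagents that add atoms: oxalyl chloride, O=C(Cl)C(Cl)=O
Why: Acid chloride formation as in step 10.

Step 14
Reactants: 16 3-O-(3,4-di-O-acetylcaffeoyl)-1-O-triethylsilyl-1,5-quinide; 19 4-O-acetyl-p-coumaroyl chloride
Product: 20 3-O-(3,4-di-O-acetylcaffeoyl)-4-O-(4-O-acetyl-p-coumaroyl)-1-O-triethylsilyl-1,5-quinide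
Conditions: 19 (1.5 equiv), DMAP (0.2 equiv), pyridine, CH2Cl2, 0 °C → rt
Reagents that add atoms: none
Why: DMAP-catalysed acyl transfer esterifies the only remaining hydroxyl, the hindered axial 4-OH, and the fast acylpyridinium pathway should outrun 3→4 migration of the caffeoyl group.

Step 15
Reactants: 20 fully protected diester lactone
Product: 21 (1R,3R,4S,5R)-3-{[(E)-3-(3,4-dihydroxyphenyl)prop-2-enoyl]oxy}-1,5-dihydroxy-4-{[(E)-3-(4-hydroxyphenyl)prop-2-enoyl]oxy}cyclohexane-1-carboxylic acid (3-O-caffeoyl-4-O-p-coumaroylquinic acid)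
Conditions: 2 M aq. HCl/THF, rt, several days, N2, dark
Reagents that add atoms: water, O
Why: Acid-catalysed hydrolysis cleaves the three aryl acetates (phenol leaving groups, more labile than the conjugated alkyl cinnamates) and the silyl ether and opens the strained γ-lactone to the hydroxy acid, while the acidic medium suppresses base-promoted acyl migration and no stereocentre is touched.

## Compound list

1 | 2,2-dimethyl-1,3-dioxan-5-one | CC1(C)OCC(=O)CO1 | starting material
2 | potassium 2,2-dimethyl-4H-1,3-dioxin-5-olate | CC1(C)OCC([O-])=CO1.[K+] | intermediate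
3 | 2,2-dimethyl-4H-1,3-dioxin-5-yl benzoate | CC1(C)OCC(OC(=O)c2ccccc2)=CO1 | intermediate
4 | 3-oxoprop-1-en-2-yl benzoate (2-benzoyloxyacrolein) | C=C(C=O)OC(=O)c1ccccc1 | intermediate
5 | buta-1,3-diene | C=CC=C | starting material
6 | (S)-1-formylcyclohex-3-en-1-yl benzoate | C1=CC[C@](OC(=O)c2ccccc2)(C=O)CC1 | intermediate
7 | (S)-1-(benzoyloxy)cyclohex-3-ene-1-carboxylic acid | C1=CC[C@](OC(=O)c2ccccc2)(C(=O)O)CC1 | intermediate
8 | sodium (S)-1-hydroxycyclohex-3-ene-1-carboxylate | C1=CC[C@](O)(C(=O)[O-])CC1.[Na+] | intermediate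
9 | (1S,4R,5R)-1-hydroxy-4-iodo-6-oxabicyclo[3.2.1]octan-7-one | O[C@@]12CC[C@@H](I)[C@@H](C1)OC2=O | intermediate
10 | (1S,5R)-1-hydroxy-6-oxabicyclo[3.2.1]oct-3-en-7-one | O[C@@]12CC=C[C@@H](C1)OC2=O | intermediate
11 | (1S,5R)-1-[(triethylsilyl)oxy]-6-oxabicyclo[3.2.1]oct-3-en-7-one | CC[Si](CC)(CC)O[C@@]12CC=C[C@@H](C1)OC2=O | intermediate
12 | (1S,3R,4R,5R)-3,4-dihydroxy-1-[(triethylsilyl)oxy]-6-oxabicyclo[3.2.1]octan-7-one | CC[Si](CC)(CC)O[C@@]12C[C@@H](O)[C@@H](O)[C@@H](C1)OC2=O | intermediate
13 | caffeic acid | O=C(O)/C=C/c1ccc(O)c(O)c1 | starting material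
14 | 3,4-di-O-acetylcaffeic acid | CC(=O)Oc1ccc(/C=C/C(=O)O)cc1OC(C)=O | intermediate
15 | 3,4-di-O-acetylcaffeoyl chloride | CC(=O)Oc1ccc(/C=C/C(Cl)=O)cc1OC(C)=O | intermediate
16 | 3-O-(3,4-di-O-acetylcaffeoyl)-1-O-triethylsilyl-1,5-quinide | CC[Si](CC)(CC)O[C@@]12C[C@@H](OC(=O)/C=C/c3ccc(OC(C)=O)c(OC(C)=O)c3)[C@@H](O)[C@@H](C1)OC2=O | intermediate
17 | p-coumaric acid | O=C(O)/C=C/c1ccc(O)cc1 | starting material
18 | 4-O-acetyl-p-coumaric acid | CC(=O)Oc1ccc(/C=C/C(=O)O)cc1 | intermediate
19 | 4-O-acetyl-p-coumaroyl chloride | CC(=O)Oc1ccc(/C=C/C(Cl)=O)cc1 | intermediate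
20 | 3-O-(3,4-di-O-acetylcaffeoyl)-4-O-(4-O-acetyl-p-coumaroyl)-1-O-triethylsilyl-1,5-quinide | CC[Si](CC)(CC)O[C@@]12C[C@@H](OC(=O)/C=C/c3ccc(OC(C)=O)c(OC(C)=O)c3)[C@@H](OC(=O)/C=C/c3ccc(OC(C)=O)cc3)[C@@H](C1)OC2=O | intermediate
21 | (1R,3R,4S,5R)-3-O-caffeoyl-4-O-p-coumaroylquinic acid | O=C(/C=C/c1ccc(O)cc1)O[C@H]1[C@H](O)C[C@](O)(C(=O)O)C[C@H]1OC(=O)/C=C/c1ccc(O)c(O)c1 | target

## Step count and risks

Total step count: 15. Longest linear sequence: 11 steps (steps 1–8, 11, 14, 15).

Steps most likely to fail:

Step 3. The unsubstituted diene may add too slowly, so that the acyloxyacrolein polymerises first, or the catalyst may not discriminate the enantiofaces well enough. The fallback keeps the same cycloaddition but separates ring formation from asymmetric induction. It sets out from 4 and 5 and returns at 7. Heating 4 with excess 5 without chiral catalyst (toluene, sealed vessel, 80–100 °C, BHT) should give racemic 1-formylcyclohex-3-en-1-yl benzoate F1. Pinnick oxidation as in step 4 gives racemic 1-(benzoyloxy)cyclohex-3-ene-1-carboxylic acid F2. Classical resolution by crystallisation with 1-phenylethylamine gives the diastereomerically pure salt 1-phenylethylammonium (S)-1-(benzoyloxy)cyclohex-3-ene-1-carboxylate F3; the amine antipode is chosen so that the salt of the (S)-acid is the less soluble one. Acidification liberates 7.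

Step 11. The acid chloride may not discriminate well between the equatorial 3-OH and the axial 4-OH (mixed mono-esters, bis-acylation), or the caffeoyl group may migrate from O3 to O4 before the second acylation. The fallback marks O3 first with a more size-sensitive silylation and reverses the order of the two acylations. It sets out from 12 and returns at 21. TBSCl/imidazole in DMF should give 3-O-tert-butyldimethylsilyl-1-O-triethylsilyl-1,5-quinide F4. Acylation of its remaining 4-OH with 19 (DMAP, pyridine) gives 4-O-(4-O-acetyl-p-coumaroyl)-3-O-tert-butyldimethylsilyl-1-O-triethylsilyl-1,5-quinide F5. HF·pyridine in THF removes both silyl groups under acidic conditions that do not promote migration, giving 4-O-(4-O-acetyl-p-coumaroyl)-1,5-quinide F6. Acylation with 15 (pyridine, −20 °C) at the secondary 3-OH, in preference to the tertiary 1-OH, gives 3-O-(3,4-di-O-acetylcaffeoyl)-4-O-(4-O-acetyl-p-coumaroyl)-1,5-quinide F7. The conditions of step 15 convert F7 to 21.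

Step 15. Slow acid hydrolysis of the aryl acetates may force a long exposure, during which the cinnamate esters can hydrolyse or the 4-O-acyl group can migrate to the liberated O5. The fallback stages the deprotection so that the acetates are cleaved by a different reaction while no alcohol is free. It sets out from 20 and returns at 21. Hydrazinium acetate in DMF at 0 °C removes the three aryl acetates by aminolysis, with O1 still silylated and O5 still in the lactone, to give 3-O-caffeoyl-4-O-p-coumaroyl-1-O-triethylsilyl-1,5-quinide F8. A short treatment with aq. HCl/THF then only has to cleave the silyl ether and open the lactone to 21.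

## Further compounds

F1 | step 3 | rac-1-formylcyclohex-3-en-1-yl benzoate | O=CC1(OC(=O)c2ccccc2)CC=CCC1
F2 | step 3 | rac-1-(benzoyloxy)cyclohex-3-ene-1-carboxylic acid | OC(=O)C1(OC(=O)c2ccccc2)CC=CCC1
F3 | step 3 | 1-phenylethylammonium (S)-1-(benzoyloxy)cyclohex-3-ene-1-carboxylate (one amine enantiomer, drawn without its configuration) | C1=CC[C@](OC(=O)c2ccccc2)(C([O-])=O)CC1.CC([NH3+])c1ccccc1
F4 | step 11 | 3-O-tert-butyldimethylsilyl-1-O-triethylsilyl-1,5-quinide | CC[Si](CC)(CC)O[C@@]12C[C@@H](O[Si](C)(C)C(C)(C)C)[C@@H](O)[C@@H](C1)OC2=O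
F5 | step 11 | 4-O-(4-O-acetyl-p-coumaroyl)-3-O-tert-butyldimethylsilyl-1-O-triethylsilyl-1,5-quinide | CC[Si](CC)(CC)O[C@@]12C[C@@H](O[Si](C)(C)C(C)(C)C)[C@@H](OC(=O)/C=C/c3ccc(OC(C)=O)cc3)[C@@H](C1)OC2=O
F6 | step 11 | 4-O-(4-O-acetyl-p-coumaroyl)-1,5-quinide | O[C@@]12C[C@@H](O)[C@@H](OC(=O)/C=C/c3ccc(OC(C)=O)cc3)[C@@H](C1)OC2=O
F7 | step 11 | 3-O-(3,4-di-O-acetylcaffeoyl)-4-O-(4-O-acetyl-p-coumaroyl)-1,5-quinide | O[C@@]12C[C@@H](OC(=O)/C=C/c3ccc(OC(C)=O)c(OC(C)=O)c3)[C@@H](OC(=O)/C=C/c3ccc(OC(C)=O)cc3)[C@@H](C1)OC2=O
F8 | step 15 | 3-O-caffeoyl-4-O-p-coumaroyl-1-O-triethylsilyl-1,5-quinide | CC[Si](CC)(CC)O[C@@]12C[C@@H](OC(=O)/C=C/c3ccc(O)c(O)c3)[C@@H](OC(=O)/C=C/c3ccc(O)cc3)[C@@H](C1)OC2=O
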